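**Plan**

- Retrosynthesis: the two side-ring C3–CH3 bonds are cut first (each methyl traced back through a CH2NMe2 group to a ring C–H), then the four aryl–CH2 bonds of the two methylene bridges, and last the aryl–C(=O) bond of the central ring.
- Enabling feature: in each side ring (C1 bridge CH2, C2 OH, C3 CH3, C4 OMe, C5 acetyl, C6 OH) the methyl-bearing C3 is ortho to the C2 hydroxyl and para to the C6 hydroxyl. Once both bridges are in place, C3–H of each side ring is the only aromatic C–H of the trimer.
- Forward: phloroglucinol is acylated (central ring), armed as a bis-Mannich base, and joined to two molecules of 2',4'-dihydroxy-6'-methoxyacetophenone by two quinone-methide alkylations. No ring is formed at any stage; three preformed benzene rings are linked.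
- The O-methyl pattern is bought with the acetophenone. The two C-methyl groups come last, by two-fold aminomethylation with dimethylmethyleneiminium iodide and hydrogenolysis.
- Stereochemistry: the single (R) centre comes from (R)-2-methylbutanoic acid and is carried through; no step creates a stereocentre.

Key step: step 5

Remark: side rings are numbered from the bridge carbon (C1), so the carbon that ends up methylated is C3. Primed locants use acetophenone numbering (C1' bears the acetyl group), so side-ring C1 = C3' and side-ring C3 = C5'. Compounds 1, 3, 5 and 8 are assumed to be purchased.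

**Route**

Step 1
Reactants: 1 (R)-2-methylbutanoic acid
Product: 2 (R)-2-methylbutanoyl chloride
Conditions: (COCl)2 (1.2 equiv), DMF (cat.), CH2Cl2, 0 °C → rt; concentrated cold, used crude
Reagents that add atoms: oxalyl chloride, O=C(Cl)C(=O)Cl
Why: Vilsmeier-type activation of the acid (oxalyl chloride, catalytic DMF) gives the acyl chloride without base at or below room temperature, conditions that offer the α-stereocentre no pathway to epimerise.

Step 2
Reactants: 2 (R)-2-methylbutanoyl chloride, 3 phloroglucinol (1.2 equiv)
Product: 4 (2R)-2-methyl-1-(2,4,6-trihydroxyphenyl)butan-1-one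
Conditions: AlCl3 (3.5 equiv), PhNO2–CH2Cl2, 0 °C → rt; ice/1 M HCl
Reagents that add atoms: none
Why: Friedel–Crafts C-acylation of phloroglucinol should stop after one acyl group because the chelated aryl ketone deactivates the ring, and holding the mixture at or below room temperature limits ketene-type erosion of the α-centre, whose integrity would be checked by chiral HPLC.

Step 3
Reactants: 4 (2R)-2-methyl-1-(2,4,6-trihydroxyphenyl)butan-1-one, 5 dimethylmethyleneiminium iodide (2.2 equiv)
Product: 7 (2R)-1-[3,5-bis(dimethylaminomethyl)-2,4,6-trihydroxyphenyl]-2-methylbutan-1-one, via mono-Mannich base 6 (not isolated)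
Conditions: CH2Cl2–MeCN, 0 °C → rt; then aq. NaHCO3 to pH 7
Reagents that add atoms: none
Why: in this phenol Mannich reaction the preformed iminium ion substitutes both remaining ring carbons of the acylphloroglucinol, each ortho and para to hydroxyl groups, and the product has no free ring position left through which it could condense with itself.

Step 4
Reactants: 7 (2R)-1-[3,5-bis(dimethylaminomethyl)-2,4,6-trihydroxyphenyl]-2-methylbutan-1-one, 8 2',4'-dihydroxy-6'-methoxyacetophenone (6 equiv)
Product: 12 des-methyl trimer (2R)-1-{3,5-bis[(5-acetyl-2,6-dihydroxy-4-methoxyphenyl)methyl]-2,4,6-trihydroxyphenyl}-2-methylbutan-1-one, via first quinone methide 9 (not isolated), via mono-bridged Mannich base 10 (not isolated), via second quinone methide 11 (not isolated)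
Conditions: 1,4-dioxane, 100 °C, slow addition of 7 to 8, N2 sweep
Reagents that add atoms: none
Why: thermal loss of dimethylamine from the zwitterionic Mannich base gives an ortho-quinone methide that is C-alkylated in a Michael-type addition by the acetophenone at C3', the enol-like carbon between its two hydroxyls (chelation of the 2'-OH to the acetyl group fixes the C3'=C4' bond, while C5' is shielded by the in-plane O-methyl group); the sequence repeats on the second arm, and the excess of 8 should suppress attack by the product.

Step 5
Reactants: 12 des-methyl trimer, 5 dimethylmethyleneiminium iodide (2.4 equiv)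
Product: 14 (2R)-1-{3,5-bis[[5-acetyl-3-(dimethylaminomethyl)-2,6-dihydroxy-4-methoxyphenyl]methyl]-2,4,6-trihydroxyphenyl}-2-methylbutan-1-one, via mono-aminomethyl trimer 13 (not isolated)
Conditions: CH2Cl2–MeCN, 0 °C → rt; then aq. NaHCO3 to pH 7, iodide washed out
Reagents that add atoms: none
Why: the iminium carbon of 5 is attacked by C3 of a side ring, ortho to the C2 hydroxyl and para to the chelated C6 hydroxyl, through a hydrogen-bonded ortho transition state; loss of the ring proton restores the arene, and the second side ring then reacts in the same way. The closest known reaction type is the ortho-aminomethylation (Mannich reaction) of phenols with a preformed iminium salt. No ring is closed and no stereocentre is formed; the step makes the two C3–CH2N bonds that become the C-methyl groups. The selectivity needed is for ring carbon over oxygen, over the bridged carbons of the central ring and over the ketone α-carbons. The substrate secures it because the central ring has no C–H, each side ring has exactly one, the soft iminium ion prefers carbon, and the chelated aryl ketones do not enolise at room temperature without added base or strong acid. The amine formed binds the liberated HI, so the medium stays near neutral and neither the methylene bridges nor the (R) α-centre should be disturbed.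

Step 6
Reactants: 14 bis(dimethylaminomethyl) trimer
Product: 16 target (2R)-1-{3,5-bis[(5-acetyl-2,6-dihydroxy-4-methoxy-3-methylphenyl)methyl]-2,4,6-trihydroxyphenyl}-2-methylbutan-1-one, via half-reduced amine 15 (not isolated)
Conditions: H2 (3 atm), 10% Pd/C, EtOH–AcOH, 40 °C
Reagents that add atoms: none
Why: catalytic hydrogenolysis of the benzylic C–N bonds of a phenolic Mannich base, activated by the ortho hydroxyl and by protonation in acetic acid, should deliver both C-methyl groups while the chelated, electron-rich aryl ketones and the diarylmethane bridges stay intact under these mild conditions.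

**Compound list**

1 | (R)-2-methylbutanoic acid | CC[C@@H](C)C(=O)O | starting material
2 | (R)-2-methylbutanoyl chloride | CC[C@@H](C)C(=O)Cl | intermediate
3 | phloroglucinol (benzene-1,3,5-triol) | Oc1cc(O)cc(O)c1 | starting material
4 | (2R)-2-methyl-1-(2,4,6-trihydroxyphenyl)butan-1-one | CC[C@@H](C)C(=O)c1c(O)cc(O)cc1O | intermediate
5 | dimethylmethyleneiminium iodide (Eschenmoser's salt) | C[N+](C)=C.[I-] | starting material
6 | (2R)-1-[3-(dimethylaminomethyl)-2,4,6-trihydroxyphenyl]-2-methylbutan-1-one (mono-Mannich base, not isolated) | CC[C@@H](C)C(=O)c1c(O)cc(O)c(CN(C)C)c1O | intermediate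
7 | (2R)-1-[3,5-bis(dimethylaminomethyl)-2,4,6-trihydroxyphenyl]-2-methylbutan-1-one | CC[C@@H](C)C(=O)c1c(O)c(CN(C)C)c(O)c(CN(C)C)c1O | intermediate
8 | 2',4'-dihydroxy-6'-methoxyacetophenone | CC(=O)c1c(O)cc(O)cc1OC | starting material
9 | first ortho-quinone methide, from 7 by loss of one dimethylamine (not isolated) | CC[C@@H](C)C(=O)C1=C(O)C(CN(C)C)=C(O)C(=C)C1=O | intermediate
10 | mono-bridged Mannich base: central ring carrying one (5-acetyl-2,6-dihydroxy-4-methoxyphenyl)methyl and one dimethylaminomethyl group (not isolated) | CC[C@@H](C)C(=O)c1c(O)c(CN(C)C)c(O)c(Cc2c(O)cc(OC)c(C(C)=O)c2O)c1O | intermediate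
11 | second ortho-quinone methide, from 10 by loss of dimethylamine (not isolated) | CC[C@@H](C)C(=O)C1=C(O)C(Cc2c(O)cc(OC)c(C(C)=O)c2O)=C(O)C(=C)C1=O | intermediate
12 | des-methyl trimer, (2R)-1-{3,5-bis[(5-acetyl-2,6-dihydroxy-4-methoxyphenyl)methyl]-2,4,6-trihydroxyphenyl}-2-methylbutan-1-one | CC[C@@H](C)C(=O)c1c(O)c(Cc2c(O)cc(OC)c(C(C)=O)c2O)c(O)c(Cc2c(O)cc(OC)c(C(C)=O)c2O)c1O | intermediate
13 | mono-aminomethyl trimer: 12 with CH2NMe2 at C3 of one side ring (not isolated) | CC[C@@H](C)C(=O)c1c(O)c(Cc2c(O)c(CN(C)C)c(OC)c(C(C)=O)c2O)c(O)c(Cc2c(O)cc(OC)c(C(C)=O)c2O)c1O | intermediate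
14 | (2R)-1-{3,5-bis[[5-acetyl-3-(dimethylaminomethyl)-2,6-dihydroxy-4-methoxyphenyl]methyl]-2,4,6-trihydroxyphenyl}-2-methylbutan-1-one | CC[C@@H](C)C(=O)c1c(O)c(Cc2c(O)c(CN(C)C)c(OC)c(C(C)=O)c2O)c(O)c(Cc2c(O)c(CN(C)C)c(OC)c(C(C)=O)c2O)c1O | intermediate
15 | half-reduced amine: one side ring C3-methyl, the other C3-CH2NMe2 (not isolated) | CC[C@@H](C)C(=O)c1c(O)c(Cc2c(O)c(C)c(OC)c(C(C)=O)c2O)c(O)c(Cc2c(O)c(CN(C)C)c(OC)c(C(C)=O)c2O)c1O | intermediate
16 | (2R)-1-{3,5-bis[(5-acetyl-2,6-dihydroxy-4-methoxy-3-methylphenyl)methyl]-2,4,6-trihydroxyphenyl}-2-methylbutan-1-one (CNP0201397.1) | CC[C@@H](C)C(=O)c1c(O)c(Cc2c(O)c(C)c(OC)c(C(C)=O)c2O)c(O)c(Cc2c(O)c(C)c(OC)c(C(C)=O)c2O)c1O | target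

**Step count**

Total: 6 steps. Longest linear sequence: 6 steps, from 1 to 16.

**Steps most likely to fail**

Step 4. The quinone methide may attack C5' of 8 (between the 4'-hydroxyl and the methoxy group) as well as C3', and the first-formed product may be alkylated again through its remaining ring C–H. Either process would give regio-isomeric trimers and oligomers that are hard to separate. The fallback reverses the polarity; it sets out from 8 and 4 and returns at 12. Compound 8 is aminomethylated once with 5 (1.0 equiv, CH2Cl2, 0 °C, NaHCO3 work-up) to 1-[3-(dimethylaminomethyl)-2,4-dihydroxy-6-methoxyphenyl]ethanone F1. F1 is purified and its regiochemistry assigned at the monomer stage, where an NOE between the methoxy protons and the remaining ring proton is expected for the 3'-isomer. F1 (2.2 equiv) is then heated with 4 in 1,4-dioxane at 90 °C. Loss of dimethylamine gives the side-ring quinone methide 4-acetyl-5-hydroxy-3-methoxy-6-methylidenecyclohexa-2,4-dien-1-one F2. F2 alkylates the two equivalent free carbons of 4 in turn, through the mono-bridged dimer (2R)-1-{3-[(5-acetyl-2,6-dihydroxy-4-methoxyphenyl)methyl]-2,4,6-trihydroxyphenyl}-2-methylbutan-1-one F3, to give 12. The nucleophile then has only two, equivalent, positions, and the regiochemical question is settled on a small, separable compound.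

Step 6. Cleavage of the two hindered benzylic C–N bonds may stall, the catalyst may be poisoned by residual iodide, or an aryl ketone may be hydrogenated under forcing conditions. The fallback is sulfur exchange followed by desulfurisation; it sets out from 14 and returns at 16. Compound 14 is heated with thiophenol (excess, EtOH, 80 °C). The quinone methides formed by loss of dimethylamine are trapped as the bis(phenylthiomethyl) trimer (2R)-1-{3,5-bis[[5-acetyl-2,6-dihydroxy-4-methoxy-3-(phenylsulfanylmethyl)phenyl]methyl]-2,4,6-trihydroxyphenyl}-2-methylbutan-1-one F4. Acetone-deactivated Raney Ni in EtOH at rt should then cleave both C–S bonds to give 16 without touching the ketones.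

Step 2. The (R) centre may be eroded by enolisation or ketene formation of the AlCl3-complexed acyl chloride, and O-acylation or diacylation may compete. The fallback acylates a protected phloroglucinol through its aryllithium; it sets out from 3 and 2 and returns at 4. Compound 3 is converted with MOMCl and i-Pr2NEt (CH2Cl2, 0 °C → rt) into 1,3,5-tris(methoxymethoxy)benzene F5. Compound 2 is converted with MeNH(OMe)·HCl and pyridine (CH2Cl2, 0 °C) into (2R)-N-methoxy-N,2-dimethylbutanamide F6. F5 is lithiated between two MOM ethers with n-BuLi (THF, 0 °C) to 2,4,6-tris(methoxymethoxy)phenyllithium F7. F7 adds to F6 at −78 °C; the chelated tetrahedral adduct prevents over-addition and, after NH4Cl quench, gives (2R)-2-methyl-1-[2,4,6-tris(methoxymethoxy)phenyl]butan-1-one F8. HCl in MeOH at rt removes the three MOM groups and returns 4 with no Lewis acid ever in contact with the stereocentre.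

**Further compounds**

F1 | step 4 | 1-[3-(dimethylaminomethyl)-2,4-dihydroxy-6-methoxyphenyl]ethanone | CC(=O)c1c(O)c(CN(C)C)c(O)cc1OC
F2 | step 4 | 4-acetyl-5-hydroxy-3-methoxy-6-methylidenecyclohexa-2,4-dien-1-one | CC(=O)C1=C(O)C(=C)C(=O)C=C1OC
F3 | step 4 | (2R)-1-{3-[(5-acetyl-2,6-dihydroxy-4-methoxyphenyl)methyl]-2,4,6-trihydroxyphenyl}-2-methylbutan-1-one | CC[C@@H](C)C(=O)c1c(O)cc(O)c(Cc2c(O)cc(OC)c(C(C)=O)c2O)c1O
F4 | step 6 | (2R)-1-{3,5-bis[[5-acetyl-2,6-dihydroxy-4-methoxy-3-(phenylsulfanylmethyl)phenyl]methyl]-2,4,6-trihydroxyphenyl}-2-methylbutan-1-one | CC[C@@H](C)C(=O)c1c(O)c(Cc2c(O)c(CSc3ccccc3)c(OC)c(C(C)=O)c2O)c(O)c(Cc2c(O)c(CSc3ccccc3)c(OC)c(C(C)=O)c2O)c1O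
F5 | step 2 | 1,3,5-tris(methoxymethoxy)benzene | COCOc1cc(OCOC)cc(OCOC)c1
F6 | step 2 | (2R)-N-methoxy-N,2-dimethylbutanamide | CC[C@@H](C)C(=O)N(C)OC
F7 | step 2 | 2,4,6-tris(methoxymethoxy)phenyllithium | [Li]c1c(OCOC)cc(OCOC)cc1OCOC
F8 | step 2 | (2R)-2-methyl-1-[2,4,6-tris(methoxymethoxy)phenyl]butan-1-one | CC[C@@H](C)C(=O)c1c(OCOC)cc(OCOC)cc1OCOC
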